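## Retrosynthetic overview

- The target is opened at the acyl C–CH2 bond of the side chain: a ring aldehyde (the formyl carbon on ring C1 becomes the ketone carbon) plus an (E)-configured C6 alkyllithium made from but-3-yn-1-ol by carboalumination; acetylation and deprotection come last.
- The ring aldehyde goes back to a 4-formyl-4-methyl-5-alkylcyclohex-2-enone: the formyl group is masked as CH2OH, the α'-carbon (future C3) is methylated twice, the alkene is hydrogenated and the ring carbonyl (future C4) is removed by Wolff–Kishner reduction.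
- The cyclohexenone comes from a catalytic asymmetric [4+2] cycloaddition of an (E)-2-methyl-2-enal (from ethyl levulinate) with a 1-carbamato-3-siloxybutadiene. This forms the C1–C6 and C2–C3 bonds, the only ring and both stereocentres.
- The strategy rests on one feature of the cyclohexane: the acyl group on quaternary C1 (which also carries methyl) and the 3-oxobutyl chain on C2 are trans, which is what a suprafacial cycloaddition to an E-trisubstituted enal leaves; C3 (CMe2) and C4 (CH2) are the α'- and carbonyl carbons of the enone that results.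

Key step: step 7

Remarks:
- The facial sense of the salen catalyst in step 7 is not asserted. Which antipode gives the (1S,6R) adduct must be settled in a first run (for example by correlation of 14).
- Enolates, alkoxides and amide anions are treated as conjugate bases of the numbered compounds and carry no numbers of their own.

## Route

Step 1
Reactants: 1 ethyl levulinate
Product: 2 ethyl 3-(2-methyl-1,3-dioxolan-2-yl)propanoate
Conditions: HOCH2CH2OH, p-TsOH·H2O (cat.), toluene, reflux (Dean–Stark)
Reagents that add atoms: ethylene glycol, OCCO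
Why: Acid-catalysed ketalisation with azeotropic removal of water protects the ketone as a dioxolane that should survive all later basic, reductive and organometallic steps.

Step 2
Reactants: 2 ethyl 3-(2-methyl-1,3-dioxolan-2-yl)propanoate
Product: 3 3-(2-methyl-1,3-dioxolan-2-yl)propanal
Conditions: i-Bu2AlH (1.05 equiv), CH2Cl2, −78 °C; MeOH, aq. potassium sodium tartrate
Reagents that add atoms: none
Why: Partial ester reduction with i-Bu2AlH at −78 °C stops at the aluminium hemiacetal, which releases the aldehyde only on hydrolytic work-up.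

Step 3
Reactants: 3 3-(2-methyl-1,3-dioxolan-2-yl)propanal; 4 2-(triphenylphosphoranylidene)propanal
Product: 5 (E)-2-methyl-5-(2-methyl-1,3-dioxolan-2-yl)pent-2-enal
Conditions: toluene, 90 °C
Reagents that add atoms: none
Why: Wittig olefination with a stabilised formyl ylide should give the (E)-2-methyl-2-enal selectively, and the α-branched conjugated product is too unreactive to olefinate a second time.

Step 4
Reactants: 6 (E)-4-methoxybut-3-en-2-one; 7 benzylamine
Product: 8 (Z)-4-(benzylamino)but-3-en-2-one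
Conditions: MeOH, 0 °C → rt
Reagents that add atoms: none
Why: Conjugate addition–elimination of the amine on the β-methoxy enone gives the vinylogous amide, held in the Z form by an N–H···O hydrogen bond.

Step 5
Reactants: 8 (Z)-4-(benzylamino)but-3-en-2-one
Product: 9 methyl benzyl[(1E)-3-oxobut-1-en-1-yl]carbamate
Conditions: NaN(SiMe3)2, THF, −78 °C; ClCO2Me, −78 → 0 °C
Reagents that add atoms: methyl chloroformate, COC(=O)Cl
Why: N-acylation of the sodium salt of the vinylogous amide gives the vinylogous imide, whose carbamate nitrogen is a weaker donor and Lewis base than a dialkylamino group, so the derived diene should tolerate a Lewis acid catalyst.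

Step 6
Reactants: 9 methyl benzyl[(1E)-3-oxobut-1-en-1-yl]carbamate
Product: 10 methyl benzyl[(1E)-3-(tert-butyldimethylsilyloxy)buta-1,3-dien-1-yl]carbamate
Conditions: NaN(SiMe3)2, THF, −78 °C; TBSCl, −78 °C → rt
Reagents that add atoms: tert-butyldimethylsilyl chloride, CC(C)(C)[Si](C)(C)Cl
Why: Kinetic deprotonation of the methyl ketone and O-silylation (silyl enol ether formation) give the 2-siloxy diene with the E enamide geometry retained.

Step 7
Reactants: 5 (E)-2-methyl-5-(2-methyl-1,3-dioxolan-2-yl)pent-2-enal; 10 methyl benzyl[(1E)-3-(tert-butyldimethylsilyloxy)buta-1,3-dien-1-yl]carbamate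
Product: 13 (1S,6R)-1-methyl-6-[2-(2-methyl-1,3-dioxolan-2-yl)ethyl]-4-oxocyclohex-2-ene-1-carbaldehyde, via endo cycloadduct silyl enol ether 11 (not isolated), via beta-carbamato ketone 12 (not isolated)
Conditions: [Cr(salen)]SbF6 (10 mol %; enantiomer selected for the (1S,6R) product; trivalent chromium; from Cr(salen)Cl and AgSbF6; salen = N,N'-bis(3,5-di-tert-butylsalicylidene)-trans-cyclohexane-1,2-diamine dianion), 4 Å MS, CH2Cl2 (concentrated), −20 °C → rt; then Bu4NF/AcOH (1:1), THF, 0 °C; then DBU, rt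
Reagents that add atoms: none
Why: Proposed new method: the cationic chromium–salen Lewis acid binds the formyl oxygen of 5 and the push–pull diene 10 adds in a concerted, asynchronous, suprafacial [4+2] cycloaddition, its CH2 terminus bonding to the β-carbon and its nitrogen-bearing terminus to the α-carbon of the enal, which closes the cyclohexene ring of 11 by intermolecular six-membered cycloaddition in which both ring bonds form in one event. The closest known reaction type is the same cationic Cr(salen)-catalysed Diels–Alder reaction of 1-carbamato-3-siloxydienes with α-substituted acroleins, which builds formyl-bearing quaternary centres; what is new is the additional β-alkyl group of the trisubstituted enal, which lowers reactivity and is met here by higher concentration, loading and temperature. The quaternary carbon C1 and the chain-bearing carbon C6 of 13 are set together: their relative configuration (formyl trans to the chain) is carried over from the E alkene of 5 by the suprafacial addition, and their absolute configuration is set by the salen ligand, which shields one face of the bound enal, while the C–N centre of 11 (endo expected) is erased afterwards. The step needs regioselectivity, which the donor pattern of the diene (carbamate nitrogen at C1, siloxy group at C3) secures, and enal-face selectivity, which is the open point; endo and exo approach to the same enal face lead to the same C1/C6 configuration, so only the face matters. In the same flask buffered fluoride cleaves the silyl enol ether to ketone 12 without touching the dioxolane, and DBU expels methyl benzylcarbamate from the β-position (E1cB) to give the enone.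

Step 8
Reactants: 13 (1S,6R)-1-methyl-6-[2-(2-methyl-1,3-dioxolan-2-yl)ethyl]-4-oxocyclohex-2-ene-1-carbaldehyde
Product: 14 (4S,5R)-4-(hydroxymethyl)-4-methyl-5-[2-(2-methyl-1,3-dioxolan-2-yl)ethyl]cyclohex-2-en-1-one
Conditions: NaBH4, EtOH/CH2Cl2 (3:7), −78 °C
Reagents that add atoms: none
Why: Chemoselective borohydride reduction: at −78 °C an aldehyde is reduced much faster than a conjugated ketone, so the formyl group should be masked as CH2OH with the enone and both stereocentres untouched.

Step 9
Reactants: 14 (4S,5R)-4-(hydroxymethyl)-4-methyl-5-[2-(2-methyl-1,3-dioxolan-2-yl)ethyl]cyclohex-2-en-1-one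
Product: 15 (4S,5R)-4-[(benzyloxy)methyl]-4-methyl-5-[2-(2-methyl-1,3-dioxolan-2-yl)ethyl]cyclohex-2-en-1-one
Conditions: 2-benzyloxy-1-methylpyridinium triflate, MgO, PhCF3, 85 °C
Reagents that add atoms: 2-benzyloxy-1-methylpyridinium triflate, C[n+]1ccccc1OCc1ccccc1.[O-]S(=O)(=O)C(F)(F)F
Why: Benzyl transfer from the 2-benzyloxypyridinium salt (Dudley benzylation) runs under neutral conditions, which avoids both an alkoxide (vinylogous retro-aldol loss of formaldehyde from the γ-hydroxymethyl enone) and acid (ketal).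

Step 10
Reactants: 15 (4S,5R)-4-[(benzyloxy)methyl]-4-methyl-5-[2-(2-methyl-1,3-dioxolan-2-yl)ethyl]cyclohex-2-en-1-one
Product: 17 (4R,5S)-4-[(benzyloxy)methyl]-4,6,6-trimethyl-5-[2-(2-methyl-1,3-dioxolan-2-yl)ethyl]cyclohex-2-en-1-one, via monomethyl enone 16 (not isolated)
Conditions: LiN(i-Pr)2, THF, −78 °C; MeI, −78 → 0 °C; then LiN(i-Pr)2, DMPU, −78 °C; MeI, −78 °C → rt
Reagents that add atoms: iodomethane, IC
Why: Kinetic α'-enolate alkylation: with C4 quaternary the enone can be deprotonated only at C6, so two deprotonation/methylation cycles should install the gem-dimethyl group next to the chain-bearing carbon, whose configuration is not touched (the descriptors change only through CIP priorities).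

Step 11
Reactants: 17 (4R,5S)-4-[(benzyloxy)methyl]-4,6,6-trimethyl-5-[2-(2-methyl-1,3-dioxolan-2-yl)ethyl]cyclohex-2-en-1-one
Product: 18 (3S,4R)-4-(hydroxymethyl)-2,2,4-trimethyl-3-[2-(2-methyl-1,3-dioxolan-2-yl)ethyl]cyclohexan-1-one
Conditions: H2 (1–3 atm), Pd(OH)2/C, EtOAc, rt
Reagents that add atoms: none
Why: Heterogeneous hydrogenation should saturate the disubstituted enone alkene and hydrogenolyse the benzyl ether in the same operation, without forming or touching a stereocentre.

Step 12
Reactants: 18 (3S,4R)-4-(hydroxymethyl)-2,2,4-trimethyl-3-[2-(2-methyl-1,3-dioxolan-2-yl)ethyl]cyclohexan-1-one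
Product: 19 [(1R,2R)-1,3,3-trimethyl-2-[2-(2-methyl-1,3-dioxolan-2-yl)ethyl]cyclohexyl]methanol
Conditions: N2H4·H2O, KOH, diethylene glycol, 130 °C then 200 °C (water distilled off)
Reagents that add atoms: none
Why: Wolff–Kishner reduction (Huang-Minlon procedure) removes the carbonyl group via its hydrazone, as is usual for ketones flanked by a gem-dimethyl carbon; dioxolane and alcohol are inert to hot alkali and neither stereocentre is α to the ketone.

Step 13
Reactants: 19 [(1R,2R)-1,3,3-trimethyl-2-[2-(2-methyl-1,3-dioxolan-2-yl)ethyl]cyclohexyl]methanol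
Product: 20 (1R,2R)-1,3,3-trimethyl-2-[2-(2-methyl-1,3-dioxolan-2-yl)ethyl]cyclohexane-1-carbaldehyde
Conditions: Dess–Martin periodinane, NaHCO3, CH2Cl2, 0 °C → rt
Reagents that add atoms: none
Why: Dess–Martin oxidation of the neopentyl primary alcohol stops at the aldehyde, which has no α-hydrogen and cannot epimerise, and the bicarbonate buffer protects the ketal.

Step 14
Reactants: 21 but-3-yn-1-ol
Product: 22 1-[(but-3-yn-1-yloxy)methyl]-4-methoxybenzene
Conditions: NaH, 4-methoxybenzyl chloride, tetrabutylammonium iodide (cat.), THF/DMF, 0 °C → rt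
Reagents that add atoms: 4-methoxybenzyl chloride, COc1ccc(CCl)cc1
Why: Williamson etherification gives a PMB ether that tolerates AlMe3 and can later be removed oxidatively beside a silyl ether.

Step 15
Reactants: 22 1-[(but-3-yn-1-yloxy)methyl]-4-methoxybenzene
Product: 25 (E)-5-[(4-methoxybenzyl)oxy]-3-methylpent-2-en-1-ol, via alkenyldimethylalane 23 (not isolated), via lithium butyl alanate 24 (not isolated)
Conditions: AlMe3 (3 equiv), Cp2ZrCl2 (0.25 equiv), CH2Cl2, 0 °C → rt; volatiles removed, hexane/THF; n-BuLi, 0 °C; (CH2O)n, rt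
Reagents that add atoms: trimethylaluminium, C[Al](C)C; paraformaldehyde (as formaldehyde), C=O
Why: Zirconium-catalysed Negishi carboalumination adds methyl and aluminium syn across the terminal alkyne with aluminium on the terminal carbon, and the alkenyl group of the derived alanate adds to formaldehyde with retention, which fixes the E trisubstituted alkene.

Step 16
Reactants: 25 (E)-5-[(4-methoxybenzyl)oxy]-3-methylpent-2-en-1-ol
Product: 26 tert-butyl{[(2E)-5-[(4-methoxybenzyl)oxy]-3-methylpent-2-en-1-yl]oxy}dimethylsilane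
Conditions: TBSCl, imidazole, DMF, rt
Reagents that add atoms: tert-butyldimethylsilyl chloride, CC(C)(C)[Si](C)(C)Cl
Why: Standard silylation of the primary allylic alcohol gives a TBS ether that should withstand DDQ, iodination and t-BuLi.

Step 17
Reactants: 26 tert-butyl{[(2E)-5-[(4-methoxybenzyl)oxy]-3-methylpent-2-en-1-yl]oxy}dimethylsilane
Product: 27 (E)-5-[(tert-butyldimethylsilyl)oxy]-3-methylpent-3-en-1-ol
Conditions: DDQ, CH2Cl2/pH 7 buffer, 0 °C
Reagents that add atoms: none
Why: Oxidative PMB cleavage by DDQ (benzylic hydride abstraction, hydrolysis of the oxocarbenium ion) leaves the silyl ether and the alkene untouched.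

Step 18
Reactants: 27 (E)-5-[(tert-butyldimethylsilyl)oxy]-3-methylpent-3-en-1-ol
Product: 28 tert-butyl{[(2E)-5-iodo-3-methylpent-2-en-1-yl]oxy}dimethylsilane
Conditions: PPh3, iodine, imidazole, CH2Cl2, 0 °C
Reagents that add atoms: iodine, [I][I]
Why: Appel-type iodination converts the primary alcohol into the iodide by SN2 displacement of the alkoxyphosphonium ion under imidazole-buffered conditions that spare the silyl ether.

Step 19
Reactants: 28 tert-butyl{[(2E)-5-iodo-3-methylpent-2-en-1-yl]oxy}dimethylsilane; 20 (1R,2R)-1,3,3-trimethyl-2-[2-(2-methyl-1,3-dioxolan-2-yl)ethyl]cyclohexane-1-carbaldehyde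
Product: 30 (4E)-6-[(tert-butyldimethylsilyl)oxy]-4-methyl-1-[(1R,2R)-1,3,3-trimethyl-2-[2-(2-methyl-1,3-dioxolan-2-yl)ethyl]cyclohexyl]hex-4-en-1-ol as a mixture of carbinol epimers, via alkyllithium 29 (not isolated)
Conditions: 28 (1.5 equiv), t-BuLi (3.0 equiv), Et2O/pentane, −78 °C; then 20, −78 → 0 °C
Reagents that add atoms: none
Why: Lithium–iodine exchange with two equivalents of t-BuLi per iodide gives the primary homoallylic alkyllithium, which adds 1,2 to the non-enolisable aldehyde; the new carbinol centre forms as a mixture and is removed in the next step.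

Step 20
Reactants: 30 (4E)-6-[(tert-butyldimethylsilyl)oxy]-4-methyl-1-[(1R,2R)-1,3,3-trimethyl-2-[2-(2-methyl-1,3-dioxolan-2-yl)ethyl]cyclohexyl]hex-4-en-1-ol
Product: 31 (4E)-6-[(tert-butyldimethylsilyl)oxy]-4-methyl-1-[(1R,2R)-1,3,3-trimethyl-2-[2-(2-methyl-1,3-dioxolan-2-yl)ethyl]cyclohexyl]hex-4-en-1-one
Conditions: Dess–Martin periodinane, NaHCO3, CH2Cl2, rt
Reagents that add atoms: none
Why: Dess–Martin oxidation of the hindered secondary alcohol gives the ketone and erases the carbinol stereocentre, while the adjacent quaternary carbon rules out epimerisation.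

Step 21
Reactants: 31 (4E)-6-[(tert-butyldimethylsilyl)oxy]-4-methyl-1-[(1R,2R)-1,3,3-trimethyl-2-[2-(2-methyl-1,3-dioxolan-2-yl)ethyl]cyclohexyl]hex-4-en-1-one
Product: 32 (4E)-6-hydroxy-4-methyl-1-[(1R,2R)-1,3,3-trimethyl-2-(3-oxobutyl)cyclohexyl]hex-4-en-1-one
Conditions: p-TsOH·H2O (0.1 equiv), acetone/H2O (10:1), rt
Reagents that add atoms: water, O
Why: Mild acid-catalysed hydrolysis (transketalisation with acetone) should remove the dioxolane and the primary silyl ether in one operation.

Step 22
Reactants: 32 (4E)-6-hydroxy-4-methyl-1-[(1R,2R)-1,3,3-trimethyl-2-(3-oxobutyl)cyclohexyl]hex-4-en-1-one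
Product: 33 (2E)-3-methyl-6-oxo-6-[(1R,2R)-1,3,3-trimethyl-2-(3-oxobutyl)cyclohexyl]hex-2-en-1-yl acetate (CNP0326957.1)
Conditions: Ac2O, pyridine, DMAP (cat.), CH2Cl2, 0 °C → rt
Reagents that add atoms: acetic anhydride, CC(=O)OC(C)=O
Why: DMAP-catalysed acylation of the primary allylic alcohol gives the acetate, and both ketones are inert to these conditions.

## Compound list

1 | ethyl levulinate (ethyl 4-oxopentanoate) | CCOC(=O)CCC(C)=O | starting material
2 | ethyl 3-(2-methyl-1,3-dioxolan-2-yl)propanoate | CCOC(=O)CCC1(C)OCCO1 | intermediate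
3 | 3-(2-methyl-1,3-dioxolan-2-yl)propanal | O=CCCC1(C)OCCO1 | intermediate
4 | 2-(triphenylphosphoranylidene)propanal | CC(C=O)=P(c1ccccc1)(c1ccccc1)c1ccccc1 | starting material
5 | (E)-2-methyl-5-(2-methyl-1,3-dioxolan-2-yl)pent-2-enal | O=C/C(C)=C/CCC1(C)OCCO1 | intermediate
6 | (E)-4-methoxybut-3-en-2-one | CO/C=C/C(C)=O | starting material
7 | benzylamine | NCc1ccccc1 | starting material
8 | (Z)-4-(benzylamino)but-3-en-2-one | CC(=O)/C=C\NCc1ccccc1 | intermediate
9 | methyl benzyl[(1E)-3-oxobut-1-en-1-yl]carbamate | COC(=O)N(Cc1ccccc1)/C=C/C(C)=O | intermediate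
10 | methyl benzyl[(1E)-3-(tert-butyldimethylsilyloxy)buta-1,3-dien-1-yl]carbamate | COC(=O)N(Cc1ccccc1)/C=C/C(=C)O[Si](C)(C)C(C)(C)C | intermediate
11 | methyl benzyl[(1R,5R,6S)-3-(tert-butyldimethylsilyloxy)-6-formyl-6-methyl-5-[2-(2-methyl-1,3-dioxolan-2-yl)ethyl]cyclohex-2-en-1-yl]carbamate (endo cycloadduct, formed in the flask) | CC1(CC[C@@H]2CC(O[Si](C)(C)C(C)(C)C)=C[C@@H](N(Cc3ccccc3)C(=O)OC)[C@@]2(C)C=O)OCCO1 | intermediate
12 | methyl benzyl[(1R,2S,3R)-2-formyl-2-methyl-3-[2-(2-methyl-1,3-dioxolan-2-yl)ethyl]-5-oxocyclohexyl]carbamate (formed in the flask) | CC1(CC[C@@H]2CC(=O)C[C@@H](N(Cc3ccccc3)C(=O)OC)[C@@]2(C)C=O)OCCO1 | intermediate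
13 | (1S,6R)-1-methyl-6-[2-(2-methyl-1,3-dioxolan-2-yl)ethyl]-4-oxocyclohex-2-ene-1-carbaldehyde (formyl trans to the chain) | CC1(CC[C@@H]2CC(=O)C=C[C@@]2(C)C=O)OCCO1 | intermediate
14 | (4S,5R)-4-(hydroxymethyl)-4-methyl-5-[2-(2-methyl-1,3-dioxolan-2-yl)ethyl]cyclohex-2-en-1-one | CC1(CC[C@@H]2CC(=O)C=C[C@@]2(C)CO)OCCO1 | intermediate
15 | (4S,5R)-4-[(benzyloxy)methyl]-4-methyl-5-[2-(2-methyl-1,3-dioxolan-2-yl)ethyl]cyclohex-2-en-1-one | CC1(CC[C@@H]2CC(=O)C=C[C@@]2(C)COCc3ccccc3)OCCO1 | intermediate
16 | 4-[(benzyloxy)methyl]-4,6-dimethyl-5-[2-(2-methyl-1,3-dioxolan-2-yl)ethyl]cyclohex-2-en-1-one, C4 and C5 arranged as in 15, C6 epimers (formed in the flask) | CC1(CC[C@@H]2C(C)C(=O)C=C[C@@]2(C)COCc3ccccc3)OCCO1 | intermediate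
17 | (4R,5S)-4-[(benzyloxy)methyl]-4,6,6-trimethyl-5-[2-(2-methyl-1,3-dioxolan-2-yl)ethyl]cyclohex-2-en-1-one | CC1(CC[C@@H]2C(C)(C)C(=O)C=C[C@@]2(C)COCc3ccccc3)OCCO1 | intermediate
18 | (3S,4R)-4-(hydroxymethyl)-2,2,4-trimethyl-3-[2-(2-methyl-1,3-dioxolan-2-yl)ethyl]cyclohexan-1-one | CC1(CC[C@@H]2C(C)(C)C(=O)CC[C@@]2(C)CO)OCCO1 | intermediate
19 | [(1R,2R)-1,3,3-trimethyl-2-[2-(2-methyl-1,3-dioxolan-2-yl)ethyl]cyclohexyl]methanol | CC1(CC[C@@H]2C(C)(C)CCC[C@@]2(C)CO)OCCO1 | intermediate
20 | (1R,2R)-1,3,3-trimethyl-2-[2-(2-methyl-1,3-dioxolan-2-yl)ethyl]cyclohexane-1-carbaldehyde | CC1(CC[C@@H]2C(C)(C)CCC[C@@]2(C)C=O)OCCO1 | intermediate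
21 | but-3-yn-1-ol | C#CCCO | starting material
22 | 1-[(but-3-yn-1-yloxy)methyl]-4-methoxybenzene | COc1ccc(COCCC#C)cc1 | intermediate
23 | dimethyl[(1E)-4-[(4-methoxybenzyl)oxy]-2-methylbut-1-en-1-yl]alumane (formed in the flask) | COc1ccc(COCC/C(C)=C/[Al](C)C)cc1 | intermediate
24 | lithium butyl(dimethyl)[(1E)-4-[(4-methoxybenzyl)oxy]-2-methylbut-1-en-1-yl]alanate (formed in the flask) | [Li+].COc1ccc(COCC/C(C)=C/[Al-](C)(C)CCCC)cc1 | intermediate
25 | (E)-5-[(4-methoxybenzyl)oxy]-3-methylpent-2-en-1-ol | COc1ccc(COCC/C(C)=C/CO)cc1 | intermediate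
26 | tert-butyl{[(2E)-5-[(4-methoxybenzyl)oxy]-3-methylpent-2-en-1-yl]oxy}dimethylsilane | COc1ccc(COCC/C(C)=C/CO[Si](C)(C)C(C)(C)C)cc1 | intermediate
27 | (E)-5-[(tert-butyldimethylsilyl)oxy]-3-methylpent-3-en-1-ol | OCC/C(C)=C/CO[Si](C)(C)C(C)(C)C | intermediate
28 | tert-butyl{[(2E)-5-iodo-3-methylpent-2-en-1-yl]oxy}dimethylsilane | ICC/C(C)=C/CO[Si](C)(C)C(C)(C)C | intermediate
29 | [(3E)-5-[(tert-butyldimethylsilyl)oxy]-3-methylpent-3-en-1-yl]lithium (formed in the flask) | [Li]CC/C(C)=C/CO[Si](C)(C)C(C)(C)C | intermediate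
30 | (4E)-6-[(tert-butyldimethylsilyl)oxy]-4-methyl-1-[(1R,2R)-1,3,3-trimethyl-2-[2-(2-methyl-1,3-dioxolan-2-yl)ethyl]cyclohexyl]hex-4-en-1-ol (carbinol epimers) | CC1(CC[C@@H]2C(C)(C)CCC[C@@]2(C)C(O)CC/C(C)=C/CO[Si](C)(C)C(C)(C)C)OCCO1 | intermediate
31 | (4E)-6-[(tert-butyldimethylsilyl)oxy]-4-methyl-1-[(1R,2R)-1,3,3-trimethyl-2-[2-(2-methyl-1,3-dioxolan-2-yl)ethyl]cyclohexyl]hex-4-en-1-one | CC1(CC[C@@H]2C(C)(C)CCC[C@@]2(C)C(=O)CC/C(C)=C/CO[Si](C)(C)C(C)(C)C)OCCO1 | intermediate
32 | (4E)-6-hydroxy-4-methyl-1-[(1R,2R)-1,3,3-trimethyl-2-(3-oxobutyl)cyclohexyl]hex-4-en-1-one | CC(=O)CC[C@@H]1C(C)(C)CCC[C@@]1(C)C(=O)CC/C(C)=C/CO | intermediate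
33 | (2E)-3-methyl-6-oxo-6-[(1R,2R)-1,3,3-trimethyl-2-(3-oxobutyl)cyclohexyl]hex-2-en-1-yl acetate (CNP0326957.1) | CC(=O)CC[C@@H]1C(C)(C)CCC[C@@]1(C)C(=O)CC/C(C)=C/COC(C)=O | target

## Step count and risks

Total step count: 22 steps. Longest linear sequence: 14 steps (steps 1–3, 7–13 and 19–22; the diene branch through steps 4–6 is equally long).

Steps most likely to fail:

Step 7 (proposed new method). The trisubstituted enal may add more slowly than the diene is consumed by desilylation or oligomerisation on the Lewis acid, or the catalyst may differentiate the two enal faces poorly. The fallback moves stereocontrol from the catalyst to a covalently bound auxiliary on a more electron-rich diene and leaves out the Lewis acid; thermal cycloadditions of chiral 1-amino-3-siloxydienes with α-substituted enals are known chemistry. It sets out from enal 5 and methoxy enone 6. Addition–elimination of (2R,5R)-2,5-diphenylpyrrolidine on 6 (MeOH, rt) gives the vinylogous amide (E)-4-[(2R,5R)-2,5-diphenylpyrrolidin-1-yl]but-3-en-2-one F1. KN(SiMe3)2 and TBSCl in THF at −78 °C give the diene (2R,5R)-1-[(1E)-3-(tert-butyldimethylsilyloxy)buta-1,3-dien-1-yl]-2,5-diphenylpyrrolidine F2. Warming F2 with 5 in toluene without catalyst should give the amino cycloadduct (1S,2R,6R)-4-(tert-butyldimethylsilyloxy)-2-[(2R,5R)-2,5-diphenylpyrrolidin-1-yl]-1-methyl-6-[2-(2-methyl-1,3-dioxolan-2-yl)ethyl]cyclohex-3-ene-1-carbaldehyde F3, in which the C2-symmetric pyrrolidine shields one diene face. Brief treatment with dilute HCl in THF at 0 °C hydrolyses the silyl enol ether and expels the protonated amine, so the route is rejoined at 13 and the auxiliary is recovered. The antipodal auxiliary is used if the facial sense requires it.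

Step 10. The second alkylation may stall because the already substituted enolate carbon is shielded by the neighbouring chain-bearing centre, so that O-methylation and proton exchange take over. The fallback brings in the second methyl group as a CH2 unit instead of by SN2 alkylation. It sets out from monomethyl enone 16, isolated after one cycle of step 10. LiN(i-Pr)2 and Me3SiCl in THF at −78 °C give the cross-conjugated silyl dienol ether {[4-[(benzyloxy)methyl]-2,4-dimethyl-3-[2-(2-methyl-1,3-dioxolan-2-yl)ethyl]cyclohexa-1,5-dien-1-yl]oxy}trimethylsilane F4. Et2Zn/CH2I2 (Simmons–Smith cyclopropanation, Furukawa variant) should react at its electron-rich enol-ether double bond and give the siloxycyclopropane 4-[(benzyloxy)methyl]-4,6-dimethyl-5-[2-(2-methyl-1,3-dioxolan-2-yl)ethyl]-1-(trimethylsilyloxy)bicyclo[4.1.0]hept-2-ene F5. K2CO3 in MeOH then opens the cyclopropanol at the bond between CH2 and the oxygen-bearing carbon, which turns the CH2 into the second methyl group and regenerates the enone, so the route is rejoined at 17.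

Step 21. While silyl ether and ketal are removed together, the free allylic alcohol may ionise under acid (allylic transposition, solvolysis), and the liberated 1,6-diketone may begin an acid-catalysed intramolecular aldol condensation. The fallback separates the two deprotections and puts the acetate on before any acid is used. It sets out from 31. Bu4NF in THF at 0 °C gives the allylic alcohol (4E)-6-hydroxy-4-methyl-1-[(1R,2R)-1,3,3-trimethyl-2-[2-(2-methyl-1,3-dioxolan-2-yl)ethyl]cyclohexyl]hex-4-en-1-one F6. Ac2O, pyridine and DMAP give the acetate (2E)-3-methyl-6-oxo-6-[(1R,2R)-1,3,3-trimethyl-2-[2-(2-methyl-1,3-dioxolan-2-yl)ethyl]cyclohexyl]hex-2-en-1-yl acetate F7. Pyridinium p-toluenesulfonate in wet acetone then exchanges the dioxolane under the mildest acid available, with the allylic oxygen already acylated, and the route is rejoined at the target 33.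

Further compounds
F1 | step 7 | (E)-4-[(2R,5R)-2,5-diphenylpyrrolidin-1-yl]but-3-en-2-one | CC(=O)/C=C/N1[C@@H](c2ccccc2)CC[C@@H]1c1ccccc1
F2 | step 7 | (2R,5R)-1-[(1E)-3-(tert-butyldimethylsilyloxy)buta-1,3-dien-1-yl]-2,5-diphenylpyrrolidine | C=C(O[Si](C)(C)C(C)(C)C)/C=C/N1[C@@H](c2ccccc2)CC[C@@H]1c1ccccc1
F3 | step 7 | (1S,2R,6R)-4-(tert-butyldimethylsilyloxy)-2-[(2R,5R)-2,5-diphenylpyrrolidin-1-yl]-1-methyl-6-[2-(2-methyl-1,3-dioxolan-2-yl)ethyl]cyclohex-3-ene-1-carbaldehyde | CC1(CC[C@@H]2CC(O[Si](C)(C)C(C)(C)C)=C[C@@H](N3[C@@H](c4ccccc4)CC[C@@H]3c3ccccc3)[C@@]2(C)C=O)OCCO1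
F4 | step 10 | {[4-[(benzyloxy)methyl]-2,4-dimethyl-3-[2-(2-methyl-1,3-dioxolan-2-yl)ethyl]cyclohexa-1,5-dien-1-yl]oxy}trimethylsilane (ring centres as in 15) | CC1(CC[C@@H]2C(C)=C(O[Si](C)(C)C)C=C[C@@]2(C)COCc3ccccc3)OCCO1
F5 | step 10 | 4-[(benzyloxy)methyl]-4,6-dimethyl-5-[2-(2-methyl-1,3-dioxolan-2-yl)ethyl]-1-(trimethylsilyloxy)bicyclo[4.1.0]hept-2-ene (C4 and C5 as in 15, cyclopropane face not assigned) | CC1(CC[C@@H]2C3(C)CC3(O[Si](C)(C)C)C=C[C@@]2(C)COCc4ccccc4)OCCO1
F6 | step 21 | (4E)-6-hydroxy-4-methyl-1-[(1R,2R)-1,3,3-trimethyl-2-[2-(2-methyl-1,3-dioxolan-2-yl)ethyl]cyclohexyl]hex-4-en-1-one | CC1(CC[C@@H]2C(C)(C)CCC[C@@]2(C)C(=O)CC/C(C)=C/CO)OCCO1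
F7 | step 21 | (2E)-3-methyl-6-oxo-6-[(1R,2R)-1,3,3-trimethyl-2-[2-(2-methyl-1,3-dioxolan-2-yl)ethyl]cyclohexyl]hex-2-en-1-yl acetate | CC1(CC[C@@H]2C(C)(C)CCC[C@@]2(C)C(=O)CC/C(C)=C/COC(C)=O)OCCO1
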